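**Plan**

Numbering: hydrindane C1 (side chain), C2 (OH), C3, C3a (CH3), C4 (Br), C5, C6, C7 (CH3, OH), C7a (H). Ring A is C1′ (=CH), C2′, C3′ (CMe2), C4′ (Br), C5′, C6′. β is the face of the angular methyl group.
Cuts: both C–Br bonds (back to carbinols of opposite configuration); ring A at C2′–C3′ and C5′–C6′ with C4′ as C=O; the C1–CH bond (aldol); C1–C2, C2–C3 and C3a–C7a (Pauson–Khand). This leaves (R)-linalool, which supplies nine of the eleven hydrindane carbons.
Enabling feature: C1′ is an sp2 carbon flanked by two allylic CH2 groups (C2′, C6′), so it is a 2-alkylidenepropane-1,3-diyl, a double allyl cation. At the ketone level C3′(Me2)–C4′–C5′ is the α,α′-dianion of 3-methylbutan-2-one, supplied as the dianion of 2,2-dimethylacetoacetic acid.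
Forward order: both hydrindane rings form together (step 6), then the C1 side chain is added (step 11), and ring A is closed last by a one-flask [3+3] annulation (step 16).
Stereochemistry: C7 comes from linalool; C4 from Shi epoxidation followed by inversion; C3a from the Pauson–Khand tether. C7a and C1 come from α-face attack, and C2 from hydride addition followed by Mitsunobu inversion. The alkene geometry comes from the syn π-allylpalladium complex, and C4′ from CBS reduction followed by inversion.

Key step: step 16

Assumption: the carbinol carbon made in step 11 (the future =CH) is carried as a mixture of epimers and drawn without configuration, because it becomes sp2 in step 16.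

**Step 1**
Reactants: 1 (R)-(−)-linalool
Product: 2 (R)-linalool triethylsilyl ether
Conditions: TESOTf, 2,6-lutidine, CH2Cl2, 0 °C
Reagents that add atoms: triethylsilyl triflate, CC[Si](CC)(CC)OS(=O)(=O)C(F)(F)F
Why: Silylation of the hindered tertiary alcohol with the silyl triflate masks the C7 oxygen, leaves the chiral-pool configuration untouched and prevents cyclisation onto the epoxide made next.

**Step 2**
Reactants: 2 (R)-linalool triethylsilyl ether
Product: 3 (3R,6R)-6,7-epoxy-3,7-dimethyl-3-(triethylsilyloxy)oct-1-ene
Conditions: D-fructose-derived Shi ketone (0.3 equiv), KHSO5 (as 2KHSO5·KHSO4·K2SO4), K2CO3, Na2B4O7 buffer, Bu4NHSO4 (cat.), MeCN–CH2(OMe)2–H2O, 0 °C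
Reagents that add atoms: potassium peroxymonosulfate, [K+].[O-]S(=O)(=O)OO
Why: Shi asymmetric epoxidation is much faster on the electron-rich trisubstituted alkene than on the vinyl group, and the spiro transition state of the D-fructose-derived dioxirane should give the (6R)-epoxide, the source of C4.

**Step 3**
Reactants: 3 (3R,6R)-6,7-epoxy-3,7-dimethyl-3-(triethylsilyloxy)oct-1-ene
Product: 4 (2R)-4-[(2R)-3,3-dimethyloxiran-2-yl]-2-methyl-2-(triethylsilyloxy)butanal
Conditions: O3, CH2Cl2, −78 °C; then Me2S, −78 °C to rt
Reagents that add atoms: ozone, [O-][O+]=O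
Why: Ozonolysis with reductive work-up cleaves the only remaining alkene to a non-enolisable α-silyloxy aldehyde without touching the epoxide.

**Step 4**
Reactants: 4 (2R)-4-[(2R)-3,3-dimethyloxiran-2-yl]-2-methyl-2-(triethylsilyloxy)butanal
Product: 5 (3R)-5-[(2R)-3,3-dimethyloxiran-2-yl]-3-methyl-3-(triethylsilyloxy)pent-1-yne
Conditions: dimethyl (1-diazo-2-oxopropyl)phosphonate, K2CO3, MeOH, 0 °C to rt
Reagents that add atoms: dimethyl (1-diazo-2-oxopropyl)phosphonate, COP(=O)(OC)C(=[N+]=[N-])C(C)=O
Why: Ohira–Bestmann (Seyferth–Gilbert) homologation turns the aldehyde into the terminal alkyne (future C7a and C1) under mild carbonate conditions that the epoxide and silyl ether tolerate.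

**Step 5**
Reactants: 5 (3R)-5-[(2R)-3,3-dimethyloxiran-2-yl]-3-methyl-3-(triethylsilyloxy)pent-1-yne
Product: 6 (3R,6R)-2,6-dimethyl-6-(triethylsilyloxy)oct-1-en-7-yn-3-ol
Conditions: Al(Oi-Pr)3 (0.2 equiv), toluene, 110 °C
Reagents that add atoms: none
Why: Aluminium-alkoxide-promoted epoxide-to-allylic-alcohol isomerisation removes a methyl proton in a syn elimination, breaks the tertiary C–O bond and leaves the secondary C–O bond (C4) intact.

**Step 6**
Reactants: 6 (3R,6R)-2,6-dimethyl-6-(triethylsilyloxy)oct-1-en-7-yn-3-ol
Product: 7 hydrindenone with C2=O and C1=C7a plus 3aβ-CH3 4α-OH 7α-CH3 7β-OTES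
Conditions: Co2(CO)8 (0.2 equiv), tetramethylthiourea (0.6 equiv), CO (1 atm), toluene, 75 °C
Reagents that add atoms: carbon monoxide, [C-]#[O+]
Why: The intramolecular Pauson–Khand reaction of the 1,7-enyne builds both rings, the C2 carbonyl and the quaternary C3a at once, and the chair-like tether should keep the C7 methyl group equatorial and the silyloxy group axial (no syn-diaxial methyl/methyl contact), which places the angular methyl cis to the C7 oxygen and trans to the C4 hydroxyl.

**Step 7**
Reactants: 7 hydrindenone with 4α-OH
Product: 8 4β-bromo hydrindenone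
Conditions: CBr4, PPh3, toluene, 80 °C
Reagents that add atoms: carbon tetrabromide, BrC(Br)(Br)Br
Why: The Appel reaction replaces the axial 4α-hydroxyl by bromide with inversion to give the equatorial 4β-bromide, a substitution precedented for neopentylic carbinols of bromoterpenoids and helped here because a competing methyl shift would put positive charge at C3a next to the electron-poor enone.

**Step 8**
Reactants: 8 4β-bromo hydrindenone
Product: 9 trans-fused 2-(triethylsilyloxy)hydrind-1-ene with 7aα-H
Conditions: Et3SiH, RhCl(PPh3)3 (5 mol %), THF, 55 °C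
Reagents that add atoms: triethylsilane, CC[SiH](CC)CC
Why: Rhodium-catalysed 1,4-hydrosilylation of the enone delivers hydride to C7a from the α face, since the β face is closed by the axial C3a methyl and C7 silyloxy groups, and this sets the trans ring fusion and gives the C1=C2 enol silane regiospecifically.

**Step 9**
Reactants: 10 2-methylenepropane-1,3-diol
Product: 11 2-(chloromethyl)prop-2-en-1-ol
Conditions: PPh3 (1 equiv), CCl4, THF, reflux, diol in excess
Reagents that add atoms: carbon tetrachloride, ClC(Cl)(Cl)Cl
Why: Appel chlorination of an excess of the symmetrical diol gives the monochloride, and any allylic transposition is degenerate.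

**Step 10**
Reactants: 11 2-(chloromethyl)prop-2-en-1-ol
Product: 12 2-(chloromethyl)prop-2-enal
Conditions: TEMPO (0.1 equiv), PhI(OAc)2, CH2Cl2, rt
Reagents that add atoms: none
Why: The TEMPO/PhI(OAc)2 oxidation of the primary allylic alcohol stops at the enal under near-neutral conditions that spare the allylic chloride.

**Step 11**
Reactants: 9 trans-fused enol silane; 12 2-(chloromethyl)prop-2-enal
Product: 13 1α-[2-(chloromethyl)-1-hydroxyprop-2-enyl] trans-hydrindan-2-one (carbinol epimers)
Conditions: BF3·OEt2, CH2Cl2, −78 °C; aqueous work-up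
Reagents that add atoms: none
Why: The Mukaiyama aldol addition occurs regiospecifically at C1 and from the α face, because the β face of C1 is flanked by the axial C3a methyl and C7 silyloxy groups, and this gives the pseudo-equatorial 1α side chain that is also favoured on equilibration.

**Step 12**
Reactants: 13 aldol
Product: 14 allylic benzoate of 13
Conditions: BzCl, pyridine, CH2Cl2, 0 °C
Reagents that add atoms: benzoyl chloride, O=C(Cl)c1ccccc1
Why: Acylation of the secondary allylic alcohol under weakly basic, cold conditions installs the leaving group for the later allylpalladium chemistry before β-elimination can compete.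

**Step 13**
Reactants: 14 β-benzoyloxy ketone
Product: 15 2β-alcohol
Conditions: NaBH4, MeOH–THF, −40 °C
Reagents that add atoms: none
Why: Borohydride reduction should take place from the α face, away from the angular methyl group that lies 1,3 to the carbonyl (the behaviour of 16-oxo steroids), to give the 2β-alcohol.

**Step 14**
Reactants: 15 2β-alcohol
Product: 16 2α-benzoate (dibenzoate allylic chloride)
Conditions: PhCO2H, PPh3, DIAD, toluene, 0 °C to rt
Reagents that add atoms: benzoic acid, OC(=O)c1ccccc1
Why: The Mitsunobu reaction inverts C2 by SN2 attack of benzoate from the open α face, which sets the 1,2-cis relationship of the target and protects the oxygen in the same operation.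

**Step 15**
Reactants: 17 ethyl 2,2-dimethyl-3-oxobutanoate
Product: 18 2,2-dimethyl-3-oxobutanoic acid
Conditions: KOH, H2O–EtOH, 0 °C to rt; then cold 1 M HCl, extraction at 0 °C, used at once
Reagents that add atoms: potassium hydroxide, [K+].[OH-]
Why: Cold saponification followed by cold acidification gives the isolable but heat-sensitive α,α-disubstituted β-keto acid.

**Step 16**
Reactants: 18 2,2-dimethyl-3-oxobutanoic acid; 16 dibenzoate allylic chloride
Product: 21 ring A ketone (E)-4-(hydrindan-1-ylmethylidene)-2,2-dimethylcyclohexanone, via dilithium dianion 19 (not isolated), via lithium keto carboxylate 20 (not isolated)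
Conditions: 18, LDA (2 equiv per 18), THF, −78 to 0 °C; then 16 and Pd(PPh3)4 (0.1 equiv), −40 °C to 45 °C, one flask
Reagents that add atoms: none
Why: Proposed new method: double deprotonation gives the carboxylate–enolate 19, whose only carbon nucleophile (the CH2 terminus, future C5′) attacks the 2-substituted π-allylpalladium complex formed first from the much more reactive allylic chloride and makes C5′–C6′ (20); on warming, zerovalent palladium ionises the secondary allylic benzoate, the tethered β-keto carboxylate binds the cationic allyl complex and loses CO2, and the tetrasubstituted enolate released at C3′ attacks the unsubstituted allyl terminus to make C2′–C3′ and the quaternary carbon. The closest known reactions are the palladium-catalysed (Tsuji–Trost) allylation of lithium ketone enolates and the decarboxylative Tsuji allylation of α,α-disubstituted β-keto acids and esters, and what is new is their union into a one-flask [3+3] annulation of one bis-nucleophile and one bis-electrophile. The one ring closure is a 6-(enolendo)-exo attack on the allyl terminus, whereas closure from C5′ would need a four-membered ring and attack at the substituted terminus next to the hydrindane is sterically closed. No stereocentre is formed; the stereo-element is the C1′=CH geometry, fixed because the hydrindanyl group takes the syn position of the allyl complex, cis to the slim C6′ chain on the central carbon, after π–σ–π equilibration that should be faster than the slow decarboxylation, so the bond made last (to C2′) ends up trans to the hydrindane from either carbinol epimer of 16. The step needs order selectivity and a regiospecific hindered enolate, and these are secured by the chloride/benzoate reactivity gap, by the blocked α-carbon of 18 (one enolisable position only) and by placing the carboxylate exactly on C3′.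

**Step 17**
Reactants: 21 ring A ketone
Product: 22 (4′R)-alcohol
Conditions: (S)-Me-CBS oxazaborolidine (0.2 equiv), catecholborane, toluene, −78 °C
Reagents that add atoms: none
Why: The Corey–Bakshi–Shibata reduction distinguishes the quaternary C3′ side from the CH2 side of the ketone under reagent control, the (S)-catalyst should give the (R)-alcohol, and catecholborane avoids hydroboration of the trisubstituted alkene.

**Step 18**
Reactants: 22 (4′R)-alcohol
Product: 23 (4′S)-bromide (dibromide with 2α-OBz and 7β-OTES)
Conditions: CBr4, PPh3, toluene, 60 °C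
Reagents that add atoms: carbon tetrabromide, BrC(Br)(Br)Br
Why: The Appel reaction on the conformationally mobile ring A carbinol should proceed by SN2 inversion through the axial oxyphosphonium conformer to give the (S)-bromide.

**Step 19**
Reactants: 23 dibromide with 2α-OBz and 7β-OTES
Product: 24 7-O-triethylsilyl ether of the target
Conditions: K2CO3 (cat.), MeOH, rt
Reagents that add atoms: none
Why: Carbonate-catalysed transesterification with methanol removes the benzoate, and the two neopentylic secondary bromides are inert to such mild base.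

**Step 20**
Reactants: 24 7-O-triethylsilyl ether of the target
Product: 25 target
Conditions: HF·pyridine, THF, 0 °C to rt
Reagents that add atoms: none
Why: Fluoride-mediated desilylation with buffered HF cleaves the tertiary silyl ether without ionising the tertiary alcohol or touching the bromides, and this gives the target.

**Compound list**

1 | (R)-(−)-linalool | C=C[C@](C)(O)CCC=C(C)C | starting material
2 | (R)-linalool triethylsilyl ether | C=C[C@](C)(O[Si](CC)(CC)CC)CCC=C(C)C | intermediate
3 | (3R,6R)-6,7-epoxy-3,7-dimethyl-3-(triethylsilyloxy)oct-1-ene | C=C[C@](C)(O[Si](CC)(CC)CC)CC[C@H]1OC1(C)C | intermediate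
4 | (2R)-4-[(2R)-3,3-dimethyloxiran-2-yl]-2-methyl-2-(triethylsilyloxy)butanal | O=C[C@](C)(O[Si](CC)(CC)CC)CC[C@H]1OC1(C)C | intermediate
5 | (3R)-5-[(2R)-3,3-dimethyloxiran-2-yl]-3-methyl-3-(triethylsilyloxy)pent-1-yne | C#C[C@](C)(O[Si](CC)(CC)CC)CC[C@H]1OC1(C)C | intermediate
6 | (3R,6R)-2,6-dimethyl-6-(triethylsilyloxy)oct-1-en-7-yn-3-ol | C#C[C@](C)(O[Si](CC)(CC)CC)CC[C@@H](O)C(C)=C | intermediate
7 | hydrindenone (C2=O, C1=C7a; 3aβ-CH3, 4α-OH, 7α-CH3, 7β-OTES) | O=C1C[C@]2(C)[C@H](O)CC[C@@](C)(O[Si](CC)(CC)CC)C2=C1 | intermediate
8 | 4β-bromo hydrindenone | O=C1C[C@]2(C)[C@@H](Br)CC[C@@](C)(O[Si](CC)(CC)CC)C2=C1 | intermediate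
9 | trans-fused 2-(triethylsilyloxy)hydrind-1-ene (7aα-H, 4β-Br) | C1=C(O[Si](CC)(CC)CC)C[C@]2(C)[C@@H](Br)CC[C@@](C)(O[Si](CC)(CC)CC)[C@@H]12 | intermediate
10 | 2-methylenepropane-1,3-diol | C=C(CO)CO | starting material
11 | 2-(chloromethyl)prop-2-en-1-ol | C=C(CO)CCl | intermediate
12 | 2-(chloromethyl)prop-2-enal | C=C(C=O)CCl | intermediate
13 | 1α-[2-(chloromethyl)-1-hydroxyprop-2-enyl] trans-hydrindan-2-one (carbinol epimers) | ClCC(=C)C(O)[C@@H]1C(=O)C[C@]2(C)[C@@H](Br)CC[C@@](C)(O[Si](CC)(CC)CC)[C@@H]12 | intermediate
14 | allylic benzoate of 13 | ClCC(=C)C(OC(=O)c3ccccc3)[C@@H]1C(=O)C[C@]2(C)[C@@H](Br)CC[C@@](C)(O[Si](CC)(CC)CC)[C@@H]12 | intermediate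
15 | 2β-alcohol | ClCC(=C)C(OC(=O)c3ccccc3)[C@@H]1[C@@H](O)C[C@]2(C)[C@@H](Br)CC[C@@](C)(O[Si](CC)(CC)CC)[C@@H]12 | intermediate
16 | 2α-benzoate (dibenzoate allylic chloride) | ClCC(=C)C(OC(=O)c3ccccc3)[C@@H]1[C@H](OC(=O)c4ccccc4)C[C@]2(C)[C@@H](Br)CC[C@@](C)(O[Si](CC)(CC)CC)[C@@H]12 | intermediate
17 | ethyl 2,2-dimethyl-3-oxobutanoate | CCOC(=O)C(C)(C)C(C)=O | starting material
18 | 2,2-dimethyl-3-oxobutanoic acid | OC(=O)C(C)(C)C(C)=O | intermediate
19 | dilithium dianion of 18 (carboxylate and terminal enolate) | [Li+].[Li+].[O-]C(=O)C(C)(C)C([O-])=C | intermediate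
20 | lithium keto carboxylate (C5′–C6′ formed) | [Li+].[O-]C(=O)C(C)(C)C(=O)CCC(=C)C(OC(=O)c3ccccc3)[C@@H]1[C@H](OC(=O)c4ccccc4)C[C@]2(C)[C@@H](Br)CC[C@@](C)(O[Si](CC)(CC)CC)[C@@H]12 | intermediate
21 | ring A ketone, (E)-4-(hydrindan-1-ylmethylidene)-2,2-dimethylcyclohexanone | CC1(C)C/C(=C/[C@@H]2[C@H](OC(=O)c3ccccc3)C[C@]4(C)[C@@H](Br)CC[C@@](C)(O[Si](CC)(CC)CC)[C@@H]24)CCC1=O | intermediate
22 | (4′R)-alcohol | CC1(C)C/C(=C/[C@@H]2[C@H](OC(=O)c3ccccc3)C[C@]4(C)[C@@H](Br)CC[C@@](C)(O[Si](CC)(CC)CC)[C@@H]24)CC[C@H]1O | intermediate
23 | (4′S)-bromide (2α-OBz, 7β-OTES) | CC1(C)C/C(=C/[C@@H]2[C@H](OC(=O)c3ccccc3)C[C@]4(C)[C@@H](Br)CC[C@@](C)(O[Si](CC)(CC)CC)[C@@H]24)CC[C@@H]1Br | intermediate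
24 | 7-O-triethylsilyl ether of the target | CC1(C)C/C(=C/[C@@H]2[C@H](O)C[C@]4(C)[C@@H](Br)CC[C@@](C)(O[Si](CC)(CC)CC)[C@@H]24)CC[C@@H]1Br | intermediate
25 | target | CC1(C)C/C(=C/[C@@H]2[C@H](O)C[C@]3(C)[C@@H](Br)CC[C@@](C)(O)[C@@H]23)CC[C@@H]1Br | target

**Step count**

Total steps: 20. Longest linear sequence: 17 (steps 1–8, 11–14, 16–20).

**Steps most likely to fail**

Step 16 (labelled step). Several processes could defeat it. The enolate may acylate on the benzoates. The hindered allyl complex may lose a proton to give a diene. The C3′ enolate may be protonated or O-allylated before C–C bond formation. The fallback makes the two bonds in separate, known operations. Starting from 16, the allylic chloride is substituted (Pd(PPh3)4 cat., THF, −40 to 0 °C) by the kinetic lithium enolate of 3-methylbutan-2-one (LDA, −78 °C) to give the isopropyl ketone F1. A Tsuji–Trost alkylation under reversible enolisation (KOt-Bu, t-BuOH–THF, Pd(PPh3)4, 40 °C) then closes the ring. Only the tetrasubstituted enolate can reach the allyl terminus through a six-membered transition state. The route is rejoined at 21.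

Step 7. Ionisation of the axial oxyphosphonium salt could lead to methyl migration, to elimination towards C5, or to no substitution at all at the neopentylic carbon. In the fallback, starting from 7, the alcohol is converted (ClCH2SO2Cl, pyridine, 0 °C) into the isolated chloromethanesulfonate F2. This is a small and very good leaving group, and it is displaced in a separate SN2 step by LiBr in DMF at 60 °C. The route is rejoined at 8.

Step 8. Hydride transfer to C7a, which sits between two fully substituted carbons, may be too slow, or 1,2-hydrosilylation may take over. The fallback uses hydrogen delivered by a directing group instead of a metal hydride conjugate addition. Starting from 7, hydrogenation with [Ir(cod)(PCy3)(py)]PF6 (H2, CH2Cl2), directed by the axial 4α-hydroxyl, gives the trans-hydrindanone F3. An Appel reaction gives the bromo ketone F4. Soft enolisation (TESOTf, Et3N, CH2Cl2) then gives the enol silane, and the regioisomer towards the neopentylic C3 is removed by chromatography. The route is rejoined at 9.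

**Further compounds**

F1 | step 16 | isopropyl ketone (C5′–C6′ formed, allylic benzoate intact) | CC(C)C(=O)CCC(=C)C(OC(=O)c3ccccc3)[C@@H]1[C@H](OC(=O)c4ccccc4)C[C@]2(C)[C@@H](Br)CC[C@@](C)(O[Si](CC)(CC)CC)[C@@H]12
F2 | step 7 | 4α-chloromethanesulfonate of 7 | O=C1C[C@]2(C)[C@H](OS(=O)(=O)CCl)CC[C@@](C)(O[Si](CC)(CC)CC)C2=C1
F3 | step 8 | trans-hydrindan-2-one with 4α-OH | O=C1C[C@]2(C)[C@H](O)CC[C@@](C)(O[Si](CC)(CC)CC)[C@H]2C1
F4 | step 8 | trans-hydrindan-2-one with 4β-Br | O=C1C[C@]2(C)[C@@H](Br)CC[C@@](C)(O[Si](CC)(CC)CC)[C@H]2C1
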